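**Plan**
- The five O-benzyl bonds are cut first (5-O, 8-O and the three B-ring oxygens), then O1–C2 of the pyranone, which leaves an open 2-methoxy-1,3-diketone.
- C4 is a lone carbonyl carbon between C4a of ring A and the methoxy-bearing C3. Both C4a–C4 and C4–C3 are therefore cut together, and C4 becomes carbon monoxide placed between an A-ring iodide (iodine at C4a, MOM-masked O1 beside it) and the enolate of the B-ring methoxymethyl ketone.
- Forward: the iodide comes from 5-hydroxyvanillin in five steps and the ketone from tribenzylgallic acid in two; rings A and B come intact from these starting materials.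
- The three-component carbonylative coupling joins the chain without closing a ring, acid then closes ring C at O1–C2, and hydrogenolysis finishes.
- Stereochemistry: the target has no stereocentre; the methine of the diketone is racemic, enolisable and becomes sp2 on ring closure.

Key step: step 8

Remark: the target SMILES is achiral, so "single enantiomer" is read as the one constitution drawn; tributyl(methoxymethyl)stannane is treated as a purchasable reagent.

**Route**

Step 1
Reactants: 1 5-hydroxyvanillin (3,4-dihydroxy-5-methoxybenzaldehyde)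
Product: 2 4-(benzyloxy)-3-hydroxy-5-methoxybenzaldehyde
Conditions: BnBr (1.0 equiv), NaHCO3, DMF, 40 °C
Reagents that add atoms: benzyl bromide, BrCc1ccccc1
Why: Williamson etherification under a weak base, in which only the 4-OH (para to the formyl group and hence the more acidic phenol) should be deprotonated, so that one equivalent of benzyl bromide is expected to stop at the 4-O-benzyl ether.

Step 2
Reactants: 2 4-(benzyloxy)-3-hydroxy-5-methoxybenzaldehyde
Product: 3 4-(benzyloxy)-3-methoxy-5-(methoxymethoxy)benzaldehyde
Conditions: MOMCl, i-Pr2NEt, CH2Cl2, 0 °C → rt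
Reagents that add atoms: chloromethyl methyl ether, COCCl
Why: Routine O-alkylation of the remaining phenol to its methoxymethyl acetal, which leaves aldehyde and benzyl ether alone and puts the only acid-labile ether of the route on the future O1.

Step 3
Reactants: 3 4-(benzyloxy)-3-methoxy-5-(methoxymethoxy)benzaldehyde
Product: 5 4-(benzyloxy)-3-methoxy-5-(methoxymethoxy)phenol, via aryl formate 4 (not isolated)
Conditions: mCPBA, CH2Cl2, 0 °C → rt; then K2CO3 (cat.), MeOH, rt
Reagents that add atoms: 3-chloroperbenzoic acid, O=C(OO)c1cccc(Cl)c1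
Why: Dakin-type Baeyer–Villiger oxidation, in which the electron-rich trioxygenated aryl group of the Criegee adduct migrates in preference to hydrogen to give the formate, and mild methanolysis then frees the phenol without touching the MOM or benzyl ethers.

Step 4
Reactants: 5 4-(benzyloxy)-3-methoxy-5-(methoxymethoxy)phenol
Product: 6 2,5-bis(benzyloxy)-1-methoxy-3-(methoxymethoxy)benzene
Conditions: BnBr, K2CO3, DMF, rt
Reagents that add atoms: benzyl bromide, BrCc1ccccc1
Why: Williamson etherification of the free phenol, which places a hydrogenolysable group on the future 5-oxygen and keeps it distinct from the MOM-masked O1.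

Step 5
Reactants: 6 2,5-bis(benzyloxy)-1-methoxy-3-(methoxymethoxy)benzene
Product: 8 1,4-bis(benzyloxy)-2-iodo-5-methoxy-3-(methoxymethoxy)benzene, via aryllithium 7 (not isolated)
Conditions: n-BuLi, THF, −20 → 0 °C; then I2, THF, −78 °C → rt
Reagents that add atoms: iodine, II
Why: Directed ortho-metalation, in which the ring C–H between the MOM ether (a better lithium-coordinating director than methoxy) and a benzyloxy group should be lithiated in preference to the C–H between benzyloxy and methoxy and to the benzylic CH2 groups at or below 0 °C, after which iodinolysis fixes iodine at the future C4a.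

Step 6
Reactants: 9 3,4,5-tris(benzyloxy)benzoic acid
Product: 11 3,4,5-tris(benzyloxy)-N-methoxy-N-methylbenzamide, via acid chloride 10 (not isolated)
Conditions: (COCl)2, DMF (cat.), CH2Cl2, 0 °C → rt; then MeNH(OMe)·HCl, Et3N, CH2Cl2, 0 °C → rt
Reagents that add atoms: N,O-dimethylhydroxylamine hydrochloride, CNOC.Cl
Why: Acid chloride formation under Vilsmeier catalysis followed by N-acylation of N,O-dimethylhydroxylamine (Weinreb amide synthesis), both of which aryl benzyl ethers tolerate.

Step 7
Reactants: 11 3,4,5-tris(benzyloxy)-N-methoxy-N-methylbenzamide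
Product: 13 2-methoxy-1-[3,4,5-tris(benzyloxy)phenyl]ethan-1-one, via lithium hemiaminal chelate 12 (not isolated)
Conditions: Bu3SnCH2OMe, n-BuLi, THF, −78 °C; then 11, −78 °C; 1 M HCl quench
Reagents that add atoms: tributyl(methoxymethyl)stannane, CCCC[Sn](CCCC)(CCCC)COC
Why: Tin–lithium exchange generates methoxymethyllithium, which should add only once because the five-membered N-methoxy chelate holds the tetrahedral adduct until the acidic quench (Weinreb ketone synthesis).

Step 8
Reactants: 8 1,4-bis(benzyloxy)-2-iodo-5-methoxy-3-(methoxymethoxy)benzene; 13 2-methoxy-1-[3,4,5-tris(benzyloxy)phenyl]ethan-1-one; 14 carbon monoxide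
Product: 15 1-[3,6-bis(benzyloxy)-4-methoxy-2-(methoxymethoxy)phenyl]-2-methoxy-3-[3,4,5-tris(benzyloxy)phenyl]propane-1,3-dione (racemic, keto–enol mixture)
Conditions: 13 (2 equiv), NaHMDS (2 equiv), THF, 0 °C; then 8, Pd(dba)2 (5 mol%), Xantphos (5 mol%), CO (3 bar), THF, 80 °C; AcOH quench
Reagents that add atoms: none
Why: Pd(0)/Xantphos should insert into the C–I bond of 8, CO migratory insertion then gives the aroylpalladium iodide (C4a–C4), the sodium enolate of 13 replaces iodide and reductive elimination (or direct enolate attack at the acyl carbon) forms C4–C3, after which the second equivalent of enolate deprotonates the β-diketone, driving the sequence forward and preventing a second acylation (the regenerated 13 is recovered). The closest known reaction type is the palladium-catalysed carbonylative α-arylation of aryl ketones with aryl iodides under low CO pressure, applied here to an α-alkoxy ketone and a 2,6-dioxygenated iodide. No ring closes in this step; only the open C4a–C4–C3 chain is assembled. The methine carbon that becomes C3 is formed without control in an enolisable 1,3-diketone, so it is racemic and is flattened in step 9. Carbonylative coupling should win over direct α-arylation because the two ortho alkoxy groups of 8 slow enolate arylation at the aryl–palladium stage while CO insertion relieves crowding, helped by CO pressure and the wide bite angle of Xantphos; C-acylation should win over O-acylation because the diketonate is the thermodynamic sink and any enol ester would be transacylated by surplus enolate; 13 has a single enolisable CH2, and the MOM and benzyl ethers are inert to the base and to Pd(0).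

Step 9
Reactants: 15 1-[3,6-bis(benzyloxy)-4-methoxy-2-(methoxymethoxy)phenyl]-2-methoxy-3-[3,4,5-tris(benzyloxy)phenyl]propane-1,3-dione
Product: 18 5,8-bis(benzyloxy)-3,7-dimethoxy-2-[3,4,5-tris(benzyloxy)phenyl]-4H-chromen-4-one, via phenol diketone 16 (not isolated), via cyclic hemiketal 17 (not isolated)
Conditions: conc. HCl, MeOH/THF, 55 °C
Reagents that add atoms: none
Why: Acid-catalysed methanolysis of the MOM acetal frees the phenol at C8a, which adds to the B-ring ketone (6-exo-trig hemiketalisation) and loses water to the pyranone as in the closing stage of a Baker–Venkataraman flavone synthesis, and because the 5-oxygen is still benzylated only O1 can close, so the 5,6,7-isomer cannot arise.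

Step 10
Reactants: 18 5,8-bis(benzyloxy)-3,7-dimethoxy-2-[3,4,5-tris(benzyloxy)phenyl]-4H-chromen-4-one
Product: 19 5,8,3',4',5'-pentahydroxy-3,7-dimethoxyflavone
Conditions: H2 (1 atm), 10% Pd/C, THF/MeOH, rt; filtration and concentration under argon
Reagents that add atoms: none
Why: Palladium-catalysed hydrogenolysis should cleave the five aryl benzyl ethers as toluene, while the methyl ethers and the tetrasubstituted vinylogous-ester C2=C3 bond are not reduced at one atmosphere and room temperature.

**Compound list**

1 | 5-hydroxyvanillin (3,4-dihydroxy-5-methoxybenzaldehyde) | COc1cc(C=O)cc(O)c1O | starting material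
2 | 4-(benzyloxy)-3-hydroxy-5-methoxybenzaldehyde | COc1cc(C=O)cc(O)c1OCc1ccccc1 | intermediate
3 | 4-(benzyloxy)-3-methoxy-5-(methoxymethoxy)benzaldehyde | COCOc1cc(C=O)cc(OC)c1OCc1ccccc1 | intermediate
4 | 4-(benzyloxy)-3-methoxy-5-(methoxymethoxy)phenyl formate (not isolated) | COCOc1cc(OC=O)cc(OC)c1OCc1ccccc1 | intermediate
5 | 4-(benzyloxy)-3-methoxy-5-(methoxymethoxy)phenol | COCOc1cc(O)cc(OC)c1OCc1ccccc1 | intermediate
6 | 2,5-bis(benzyloxy)-1-methoxy-3-(methoxymethoxy)benzene | COCOc1cc(OCc2ccccc2)cc(OC)c1OCc1ccccc1 | intermediate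
7 | [3,6-bis(benzyloxy)-4-methoxy-2-(methoxymethoxy)phenyl]lithium (not isolated) | COCOc1c([Li])c(OCc2ccccc2)cc(OC)c1OCc1ccccc1 | intermediate
8 | 1,4-bis(benzyloxy)-2-iodo-5-methoxy-3-(methoxymethoxy)benzene | COCOc1c(I)c(OCc2ccccc2)cc(OC)c1OCc1ccccc1 | intermediate
9 | 3,4,5-tris(benzyloxy)benzoic acid | O=C(O)c1cc(OCc2ccccc2)c(OCc2ccccc2)c(OCc2ccccc2)c1 | starting material
10 | 3,4,5-tris(benzyloxy)benzoyl chloride (not isolated) | O=C(Cl)c1cc(OCc2ccccc2)c(OCc2ccccc2)c(OCc2ccccc2)c1 | intermediate
11 | 3,4,5-tris(benzyloxy)-N-methoxy-N-methylbenzamide | CON(C)C(=O)c1cc(OCc2ccccc2)c(OCc2ccccc2)c(OCc2ccccc2)c1 | intermediate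
12 | lithium 2-methoxy-1-[methoxy(methyl)amino]-1-[3,4,5-tris(benzyloxy)phenyl]ethan-1-olate (chelated tetrahedral adduct, racemic, not isolated) | COCC(O[Li])(N(C)OC)c1cc(OCc2ccccc2)c(OCc2ccccc2)c(OCc2ccccc2)c1 | intermediate
13 | 2-methoxy-1-[3,4,5-tris(benzyloxy)phenyl]ethan-1-one | COCC(=O)c1cc(OCc2ccccc2)c(OCc2ccccc2)c(OCc2ccccc2)c1 | intermediate
14 | carbon monoxide | [C-]#[O+] | starting material
15 | 1-[3,6-bis(benzyloxy)-4-methoxy-2-(methoxymethoxy)phenyl]-2-methoxy-3-[3,4,5-tris(benzyloxy)phenyl]propane-1,3-dione (racemic, enolisable) | COCOc1c(C(=O)C(OC)C(=O)c2cc(OCc3ccccc3)c(OCc3ccccc3)c(OCc3ccccc3)c2)c(OCc2ccccc2)cc(OC)c1OCc1ccccc1 | intermediate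
16 | 1-[3,6-bis(benzyloxy)-2-hydroxy-4-methoxyphenyl]-2-methoxy-3-[3,4,5-tris(benzyloxy)phenyl]propane-1,3-dione (racemic, not isolated) | COc1cc(OCc2ccccc2)c(C(=O)C(OC)C(=O)c2cc(OCc3ccccc3)c(OCc3ccccc3)c(OCc3ccccc3)c2)c(O)c1OCc1ccccc1 | intermediate
17 | 5,8-bis(benzyloxy)-2-hydroxy-3,7-dimethoxy-2-[3,4,5-tris(benzyloxy)phenyl]chroman-4-one (diastereomer mixture, racemic, not isolated) | COc1cc(OCc2ccccc2)c2c(c1OCc1ccccc1)OC(O)(c1cc(OCc3ccccc3)c(OCc3ccccc3)c(OCc3ccccc3)c1)C(OC)C2=O | intermediate
18 | 5,8-bis(benzyloxy)-3,7-dimethoxy-2-[3,4,5-tris(benzyloxy)phenyl]-4H-chromen-4-one | COc1cc(OCc2ccccc2)c2c(=O)c(OC)c(-c3cc(OCc4ccccc4)c(OCc4ccccc4)c(OCc4ccccc4)c3)oc2c1OCc1ccccc1 | intermediate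
19 | 5,8,3',4',5'-pentahydroxy-3,7-dimethoxyflavone (achiral) | COc1cc(O)c2c(=O)c(OC)c(-c3cc(O)c(O)c(O)c3)oc2c1O | target

**Count**

Total steps: 10. Longest linear sequence: 8 steps (steps 1–5, then 8, 9, 10); the ketone arm (steps 6–7) joins at step 8.

**Steps most likely to fail**

Step 8. At the crowded 2,6-dioxygenated aroylpalladium stage, CO insertion or capture by the α-methoxy enolate may be too slow, so that hydrodeiodination, direct arylation or O-acylation takes over. The fallback brings C4 in at the aldehyde oxidation level and forms the same two bonds in separate operations. It sets out from 8 and 13. Iodine–lithium exchange on 8 (n-BuLi, THF, −78 °C) regenerates 7, which is quenched with DMF to give 3,6-bis(benzyloxy)-4-methoxy-2-(methoxymethoxy)benzaldehyde F1 (C4a–C4). Aldol addition of the lithium enolate of 13 (LiHMDS, THF, −78 °C) to F1 should give 3-[3,6-bis(benzyloxy)-4-methoxy-2-(methoxymethoxy)phenyl]-3-hydroxy-2-methoxy-1-[3,4,5-tris(benzyloxy)phenyl]propan-1-one F2 (C4–C3; the diastereomer mixture is of no consequence). Dess–Martin oxidation (NaHCO3, CH2Cl2) of the β-hydroxy ketone returns to the route at 15.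

Step 5. Lithiation may occur at the other ring C–H (between benzyloxy and methoxy) or at a benzylic CH2 with subsequent [1,2]-Wittig shift. The fallback replaces the MOM group during metalation by a much stronger, removable director and sets out from 6. Methanolic HCl removes the MOM group to give 2,5-bis(benzyloxy)-3-methoxyphenol F3. Carbamoylation (ClCONEt2, NaH, THF) gives 2,5-bis(benzyloxy)-3-methoxyphenyl diethylcarbamate F4. s-BuLi/TMEDA in THF at −78 °C should lithiate only the one free position ortho to the carbamate, fast enough to outrun benzylic deprotonation, and iodine then gives 2,5-bis(benzyloxy)-6-iodo-3-methoxyphenyl diethylcarbamate F5. Reductive carbamate cleavage with Cp2Zr(H)Cl in THF, which spares the aryl iodide, gives 2,5-bis(benzyloxy)-6-iodo-3-methoxyphenol F6. MOMCl/i-Pr2NEt then returns to the route at 8.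

Step 10. Hydrogenolysis may stall at partly benzylated stages through fouling of the catalyst by the polyphenol, or the 5,8-hydroquinone may be oxidised by air during filtration from the palladium. The fallback is a Lewis-acid debenzylation in place of the reductive one: BCl3 with pentamethylbenzene as benzyl-cation trap in CH2Cl2 at −78 °C, methanol quench, directly from 18 to 19. It needs no metal filtration, makes no new compound, and at this temperature the two methyl ethers should survive.

**Further compounds**

F1 | step 8 | 3,6-bis(benzyloxy)-4-methoxy-2-(methoxymethoxy)benzaldehyde | COCOc1c(C=O)c(OCc2ccccc2)cc(OC)c1OCc1ccccc1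
F2 | step 8 | 3-[3,6-bis(benzyloxy)-4-methoxy-2-(methoxymethoxy)phenyl]-3-hydroxy-2-methoxy-1-[3,4,5-tris(benzyloxy)phenyl]propan-1-one (diastereomer mixture, racemic) | COCOc1c(C(O)C(OC)C(=O)c2cc(OCc3ccccc3)c(OCc3ccccc3)c(OCc3ccccc3)c2)c(OCc2ccccc2)cc(OC)c1OCc1ccccc1
F3 | step 5 | 2,5-bis(benzyloxy)-3-methoxyphenol | COc1cc(OCc2ccccc2)cc(O)c1OCc1ccccc1
F4 | step 5 | 2,5-bis(benzyloxy)-3-methoxyphenyl diethylcarbamate | CCN(CC)C(=O)Oc1cc(OCc2ccccc2)cc(OC)c1OCc1ccccc1
F5 | step 5 | 2,5-bis(benzyloxy)-6-iodo-3-methoxyphenyl diethylcarbamate | CCN(CC)C(=O)Oc1c(I)c(OCc2ccccc2)cc(OC)c1OCc1ccccc1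
F6 | step 5 | 2,5-bis(benzyloxy)-6-iodo-3-methoxyphenol | COc1cc(OCc2ccccc2)c(I)c(O)c1OCc1ccccc1
F0 | step 10 | none | none
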